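Ring A of the target, a hexasubstituted benzene, is cut at C1–C(=O) and C2–O: the neighbouring C1 benzoyl and C2 hydroxyl groups are treated as benzoic acid added across a C1–C2 aryne. In one operation fluoride releases that aryne from an ortho-silylaryl triflate, benzoate adds through oxygen at C2 and the C1 anion captures the acyl group, so both bonds and the ortho-hydroxy ketone arise together. The precursor is a fully substituted benzene carrying SiMe3 at C1, triflate at C2, prenyl groups at C3 and C5, OMe at C4 and a MOM ether at C6; its two phenol oxygens are told apart from the start as MOM ether and diethylcarbamate.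

Key step: step 8

Remark on numbering: ring A is numbered as in the benzophenone (C1 benzoyl, C2 and C6 oxygen, C3 and C5 prenyl, C4 methoxy), and these ring numbers are used for every intermediate.
Remark on stereochemistry: no compound of the route has a stereocentre or a stereogenic double bond.
Remark on protecting groups: a ring carbon that bears SiMe3 and is flanked by donor oxygens is expected to be cleaved by acid. The oxygen that becomes the triflate is therefore carried as an N,N-diethylcarbamate, which is removed by hydride. As the strongest ortho-director present, the carbamate also fixes the site of the silylation and of the first prenylation.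

Step 1
Reactants: 1 5-methoxyresorcinol
Product: 2 3-methoxy-5-(methoxymethoxy)phenol
Conditions: NaH (1 equiv), MOMCl (1 equiv), DMF, 0 °C to rt
Reagents that add atoms: chloromethyl methyl ether (MOMCl), COCCl
Why: Williamson-type O-alkylation of the monosodium phenoxide should give the mono-MOM ether; the statistical distribution is tolerated at this first step because the diol and the bis-ether are cheap, differ widely in polarity and the recovered diol can be resubmitted.

Step 2
Reactants: 2 3-methoxy-5-(methoxymethoxy)phenol
Product: 3 3-methoxy-5-(methoxymethoxy)phenyl N,N-diethylcarbamate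
Conditions: NaH, ClC(O)NEt2, THF, 0 °C to rt
Reagents that add atoms: N,N-diethylcarbamoyl chloride, CCN(CC)C(Cl)=O
Why: O-Carbamoylation of the sodium phenoxide (acyl substitution at the carbamoyl chloride) should be clean because the phenoxide is the only nucleophile present, and it installs a base-stable group that directs ortho-metalation more strongly than the MOM ether.

Step 3
Reactants: 3 3-methoxy-5-(methoxymethoxy)phenyl N,N-diethylcarbamate
Product: 4 5-methoxy-3-(methoxymethoxy)-2-(trimethylsilyl)phenyl N,N-diethylcarbamate
Conditions: s-BuLi, TMEDA, THF, −78 °C; TMSCl, −78 °C to rt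
Reagents that add atoms: chlorotrimethylsilane, C[Si](C)(C)Cl
Why: Directed ortho-metalation should take place at C1, the ring C–H flanked by the carbamate and MOM oxygens and so activated by the two strongest directing groups, and silylation at −78 °C should precede any anionic ortho-Fries shift; the silicon placed here is the later aryne trigger and blocks this position.

Step 4
Reactants: 4 5-methoxy-3-(methoxymethoxy)-2-(trimethylsilyl)phenyl N,N-diethylcarbamate; 5 prenyl bromide (1-bromo-3-methylbut-2-ene)
Product: 6 3-methoxy-5-(methoxymethoxy)-2-(3-methylbut-2-enyl)-6-(trimethylsilyl)phenyl N,N-diethylcarbamate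
Conditions: s-BuLi, TMEDA, THF, −78 °C; CuBr·SMe2, −78 °C; 5, −78 °C to rt
Reagents that add atoms: none
Why: Directed ortho-metalation should now occur at C3, the one free position ortho to the carbamate (between carbamate and OMe), because the carbamate outranks the MOM ether as a director; transmetalation to the arylcopper at −78 °C suppresses the anionic ortho-Fries rearrangement and allows allylic substitution at the primary carbon of prenyl bromide.

Step 5
Reactants: 6 3-methoxy-5-(methoxymethoxy)-2-(3-methylbut-2-enyl)-6-(trimethylsilyl)phenyl N,N-diethylcarbamate
Product: 7 3-methoxy-5-(methoxymethoxy)-2-(3-methylbut-2-enyl)-6-(trimethylsilyl)phenol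
Conditions: LiAlH4, THF, reflux; then H2O, aq NaOH
Reagents that add atoms: none
Why: Hydride attack on the carbamate carbonyl (reductive carbamate cleavage) should release the phenoxide without any acid, so the C–Si bond on the electron-rich ring, the MOM ether and the alkene are left untouched.

Step 6
Reactants: 7 3-methoxy-5-(methoxymethoxy)-2-(3-methylbut-2-enyl)-6-(trimethylsilyl)phenol; 5 prenyl bromide (1-bromo-3-methylbut-2-ene)
Product: 8 3-methoxy-5-(methoxymethoxy)-2,4-bis(3-methylbut-2-enyl)-6-(trimethylsilyl)phenol
Conditions: n-BuLi (1 equiv), THF, −78 °C; s-BuLi, TMEDA, −78 to −40 °C; CuBr·SMe2, −78 °C; 5, −78 °C to rt; aq work-up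
Reagents that add atoms: none
Why: After O-deprotonation, directed ortho-metalation of the lithium phenoxide should occur at C5, the only ring C–H, which lies between the MOM and OMe oxygens; the phenoxide oxygen is a poor director for lateral deprotonation of the neighbouring prenyl CH2 and, flanked by SiMe3 and prenyl, is too hindered for O-alkylation, so cupration and allylic substitution should install the second prenyl group on carbon.

Step 7
Reactants: 8 3-methoxy-5-(methoxymethoxy)-2,4-bis(3-methylbut-2-enyl)-6-(trimethylsilyl)phenol
Product: 9 3-methoxy-5-(methoxymethoxy)-2,4-bis(3-methylbut-2-enyl)-6-(trimethylsilyl)phenyl trifluoromethanesulfonate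
Conditions: n-BuLi (1 equiv), Et2O, −78 °C; Tf2O, −78 to 0 °C
Reagents that add atoms: trifluoromethanesulfonic anhydride, O=S(=O)(OS(=O)(=O)C(F)(F)F)C(F)(F)F
Why: O-Sulfonylation of the lithium phenoxide with triflic anhydride at low temperature is the standard conversion of hindered ortho-silylphenols into ortho-silylaryl triflates, and the MOM ether, the C–Si bond and the alkenes should be inert to it.

Step 8
Reactants: 9 3-methoxy-5-(methoxymethoxy)-2,4-bis(3-methylbut-2-enyl)-6-(trimethylsilyl)phenyl trifluoromethanesulfonate; 10 benzoic acid
Product: 12 2-hydroxy-4-methoxy-6-(methoxymethoxy)-3,5-bis(3-methylbut-2-enyl)benzophenone, via aryne 11 (not isolated)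
Conditions: PhCO2H (1.2 equiv), CsF (4 equiv), THF, 125 °C, sealed tube
Reagents that add atoms: none
Why: Fluoride attacks silicon and triflate leaves from the neighbouring carbon, giving aryne 11; PhCO2Cs formed from 10 and CsF adds through oxygen at C2, and the C1 aryl anion then attacks the adjacent ester carbonyl via a fused four-membered alkoxide that opens to the C2 phenoxide with the benzoyl group on C1 (a 1,3 O-to-C acyl shift of anionic Fries type). The closest known reaction type is the fluoride-triggered insertion of arynes from ortho-silylaryl triflates into the C–O bond of carboxylic acids, which gives ortho-hydroxyaryl ketones. No ring is retained and no stereocentre is formed. The step needs regioselective addition (oxygen at C2, acyl at C1), which the σ-withdrawing C6 alkoxy group should secure by distorting the aryne so that the nucleophile attacks the remote carbon C2 and negative charge builds up at C1 next to oxygen. It also needs acyl transfer to outrun protonation of the C1 anion, which is favoured by keeping the acid as its cesium salt under excess CsF and by the high temperature; an ene reaction of the C3 prenyl group would require a strained bicyclic transition state and should not compete.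

Step 9
Reactants: 12 2-hydroxy-4-methoxy-6-(methoxymethoxy)-3,5-bis(3-methylbut-2-enyl)benzophenone
Product: 13 2,6-dihydroxy-4-methoxy-3,5-bis(3-methylbut-2-enyl)benzophenone (target)
Conditions: 3 M aq HCl, MeOH, rt
Reagents that add atoms: none
Why: Acid-catalysed methanolysis of the MOM acetal, which sits ortho to the ketone and is cleaved readily, should proceed in dilute acid at room temperature without cyclizing the prenyl groups onto the neighbouring phenols; no silicon is left to be lost and no stereocentre is involved.

Compound list
1 | 5-methoxyresorcinol (5-methoxybenzene-1,3-diol) | COc1cc(O)cc(O)c1 | starting material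
2 | 3-methoxy-5-(methoxymethoxy)phenol | COCOc1cc(O)cc(OC)c1 | intermediate
3 | 3-methoxy-5-(methoxymethoxy)phenyl N,N-diethylcarbamate | CCN(CC)C(=O)Oc1cc(OC)cc(OCOC)c1 | intermediate
4 | 5-methoxy-3-(methoxymethoxy)-2-(trimethylsilyl)phenyl N,N-diethylcarbamate | CCN(CC)C(=O)Oc1cc(OC)cc(OCOC)c1[Si](C)(C)C | intermediate
5 | prenyl bromide (1-bromo-3-methylbut-2-ene) | CC(C)=CCBr | starting material
6 | 3-methoxy-5-(methoxymethoxy)-2-(3-methylbut-2-enyl)-6-(trimethylsilyl)phenyl N,N-diethylcarbamate | CCN(CC)C(=O)Oc1c(CC=C(C)C)c(OC)cc(OCOC)c1[Si](C)(C)C | intermediate
7 | 3-methoxy-5-(methoxymethoxy)-2-(3-methylbut-2-enyl)-6-(trimethylsilyl)phenol | COCOc1cc(OC)c(CC=C(C)C)c(O)c1[Si](C)(C)C | intermediate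
8 | 3-methoxy-5-(methoxymethoxy)-2,4-bis(3-methylbut-2-enyl)-6-(trimethylsilyl)phenol | COCOc1c(CC=C(C)C)c(OC)c(CC=C(C)C)c(O)c1[Si](C)(C)C | intermediate
9 | 3-methoxy-5-(methoxymethoxy)-2,4-bis(3-methylbut-2-enyl)-6-(trimethylsilyl)phenyl trifluoromethanesulfonate | COc1c(CC=C(C)C)c(OS(=O)(=O)C(F)(F)F)c([Si](C)(C)C)c(OCOC)c1CC=C(C)C | intermediate
10 | benzoic acid | OC(=O)c1ccccc1 | starting material
11 | 4-methoxy-6-(methoxymethoxy)-3,5-bis(3-methylbut-2-enyl)-1,2-didehydrobenzene (the C1–C2 aryne of ring A; not isolated) | COC1=C(CC=C(C)C)C#CC(OCOC)=C1CC=C(C)C | intermediate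
12 | 2-hydroxy-4-methoxy-6-(methoxymethoxy)-3,5-bis(3-methylbut-2-enyl)benzophenone | COCOc1c(CC=C(C)C)c(OC)c(CC=C(C)C)c(O)c1C(=O)c1ccccc1 | intermediate
13 | 2,6-dihydroxy-4-methoxy-3,5-bis(3-methylbut-2-enyl)benzophenone | COc1c(CC=C(C)C)c(O)c(C(=O)c2ccccc2)c(O)c1CC=C(C)C | target

Total step count: 9
Longest linear sequence: 9 steps (1 to 13)

Steps most likely to fail

First, step 8, the key step. The C1 aryl anion may be protonated before it reaches the ester carbonyl, so that the sequence stops at the O-aryl benzoate stage. Fluoride may also remove silicon without expulsion of triflate, or benzoate may add at C1 and not at the more hindered C2. The fallback forgoes the aryne and relies on directed metalation. It sets out from 8: O-alkylation (NaH, MOMCl, DMF, 0 °C) should give [4-methoxy-2,6-bis(methoxymethoxy)-3,5-bis(3-methylbut-2-enyl)phenyl]trimethylsilane F1. Fluoride-mediated protodesilylation (TBAF, wet DMF, 80 °C) should then give 3-methoxy-1,5-bis(methoxymethoxy)-2,4-bis(3-methylbut-2-enyl)benzene F2. Directed ortho-metalation of its only ring C–H, between the two MOM oxygens (n-BuLi, THF, 0 °C), and acylation with N-methoxy-N-methylbenzamide should give [4-methoxy-2,6-bis(methoxymethoxy)-3,5-bis(3-methylbut-2-enyl)phenyl](phenyl)methanone F3. Acidic methanolysis of both MOM ethers (3 M aq HCl, MeOH, rt) then gives the target, so the route is rejoined at 13.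

Second, step 6. The electron-rich lithium phenoxide may resist the second deprotonation or be metalated too slowly in its aggregates, so that C5 stays unfunctionalized. O-alkylation of the phenoxide by prenyl bromide is the other way the step could go astray. The fallback changes the order and metalates the neutral carbamate before the hydride cleavage. It sets out from 6: metalation at C5, cupration and allylic substitution (s-BuLi, TMEDA, THF, −78 °C; CuBr·SMe2; 5) should give 3-methoxy-5-(methoxymethoxy)-2,4-bis(3-methylbut-2-enyl)-6-(trimethylsilyl)phenyl N,N-diethylcarbamate F4. Hydride cleavage of the carbamate (LiAlH4, THF, reflux) then rejoins the route at 8. This order is held in reserve because the carbamate may direct the base to the neighbouring prenyl CH2.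

Third, step 4. The ortho-lithiated carbamate may undergo the anionic ortho-Fries shift before it is transmetalated, or the arylcopper may attack the tertiary terminus of prenyl bromide (allylic transposition), so that the side chain is not installed cleanly. The fallback builds the side chain in two stages and sets out from 4. The same lithiation is followed by direct capture of the aryllithium at −78 °C with allyl bromide, a small and fast electrophile with equivalent termini. This should give 3-methoxy-5-(methoxymethoxy)-2-(prop-2-enyl)-6-(trimethylsilyl)phenyl N,N-diethylcarbamate F5. Olefin cross-metathesis with 2-methyl-2-butene (second-generation Grubbs catalyst, CH2Cl2, 40 °C) should convert the allyl group into a prenyl group, and the route is rejoined at 6.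

Further compounds
F1 | step 8 | [4-methoxy-2,6-bis(methoxymethoxy)-3,5-bis(3-methylbut-2-enyl)phenyl]trimethylsilane | COCOc1c(CC=C(C)C)c(OC)c(CC=C(C)C)c(OCOC)c1[Si](C)(C)C
F2 | step 8 | 3-methoxy-1,5-bis(methoxymethoxy)-2,4-bis(3-methylbut-2-enyl)benzene | COCOc1cc(OCOC)c(CC=C(C)C)c(OC)c1CC=C(C)C
F3 | step 8 | [4-methoxy-2,6-bis(methoxymethoxy)-3,5-bis(3-methylbut-2-enyl)phenyl](phenyl)methanone | COCOc1c(CC=C(C)C)c(OC)c(CC=C(C)C)c(OCOC)c1C(=O)c1ccccc1
F4 | step 6 | 3-methoxy-5-(methoxymethoxy)-2,4-bis(3-methylbut-2-enyl)-6-(trimethylsilyl)phenyl N,N-diethylcarbamate | CCN(CC)C(=O)Oc1c(CC=C(C)C)c(OC)c(CC=C(C)C)c(OCOC)c1[Si](C)(C)C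
F5 | step 4 | 3-methoxy-5-(methoxymethoxy)-2-(prop-2-enyl)-6-(trimethylsilyl)phenyl N,N-diethylcarbamate | CCN(CC)C(=O)Oc1c(CC=C)c(OC)cc(OCOC)c1[Si](C)(C)C
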